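**Retrosynthetic overview**

1. 12 ⇐ 11: the C11 aldehyde comes from a Weinreb amide by hydrozirconation, which leaves the methyl ester alone.
2. 11 ⇐ 4 + 10: C5–C6 sp3–sp3 Suzuki–Miyaura coupling of bromide 4 (C6–C11 plus butyl) with the 9-BBN borane of alkene 9 (furan, acetate, C1–C5); 9 ⇐ bromofuran 6 + pent-4-enylzinc bromide 8 (Negishi).
3. 4 ⇐ 2: aminolytic opening of the lactone (acyl arm C9–C11, alkoxy arm C7–C6), then OH → Br.
4. 2 ⇐ 1: side-chain C8 (C1 = CH2 on furan C5, C11 = CHO) bears n-butyl and two arms that both begin CH2CH2 (C9–C10 and C7–C6); this is C4 of prochiral 4-butylcyclohexanone with C11 as the carbonyl carbon, and an enantioselective Baeyer–Villiger oxidation inserts O into the C11–C6 bond.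
5. Ring order: the oxepan-2-one ring of 2 is the only ring made (step 1, by ring expansion) and is opened again in step 2; the furan ring is bought.

Key step: step 1

Assumption: the sense of induction of the chiral Sc(III)/N,N'-dioxide catalyst in step 1 follows the ligand antipode, and the antipode that favours (S)-2 is used; methyl 2-(furan-2-yl)acetate (5) is taken as a catalogue compound.

**Route**

Step 1
Reactants: 1 4-butylcyclohexanone
Product: 2 (5S)-5-butyloxepan-2-one
Conditions: Sc(OTf)3 (5 mol%), chiral C2-symmetric N,N'-dioxide bis(2,4,6-triisopropylanilide) ligand (6 mol%), mCPBA (1.2 equiv), EtOAc, −20 °C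
Reagents that add atoms: mCPBA (3-chloroperoxybenzoic acid), OOC(=O)c1cccc(Cl)c1
Why: This is a catalytic asymmetric Baeyer–Villiger oxidation, a desymmetrisation of a prochiral 4-substituted cyclohexanone by a chiral Lewis acid/peracid system, in which the Sc(III)-bound ketone adds mCPBA to a Criegee adduct and one of the two enantiotopic α-CH2 groups migrates from carbon to oxygen as 3-chlorobenzoate leaves. The seven-membered ring arises by this 1,2-shift, a ring expansion that inserts O into one C(O)–CH2 bond of the six-membered ring, so it is not a cyclisation and no ring-closure mode applies. No bond at C4 is made or broken; its configuration is fixed solely by which CH2 migrates, and that choice is made in the chiral pocket of the ligand-bound Criegee intermediate, where only one C–C bond can lie antiperiplanar to the O–O bond. The step needs enantiotopic-group selectivity only, since both candidates are CH2 and there is no regiochemical question. The equatorial butyl group should help by locking one chair, so that the two α-methylenes sit in distinct positions relative to the catalyst. The lactone cannot be oxidised further under the conditions.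

Step 2
Reactants: 2 (5S)-5-butyloxepan-2-one
Product: 3 (4S)-4-(2-hydroxyethyl)-N-methoxy-N-methyloctanamide
Conditions: MeNH(OMe)·HCl, AlMe3, CH2Cl2, 0 °C → rt; aqueous work-up
Reagents that add atoms: N,O-dimethylhydroxylamine hydrochloride, CNOC.Cl
Why: Weinreb aminolysis of a lactone by the aluminium amide should open the ring at the acyl C–O bond only, freeing the C6 hydroxyl and capping C11 as the N-methoxy-N-methylamide without touching the remote stereocentre.

Step 3
Reactants: 3 (4S)-4-(2-hydroxyethyl)-N-methoxy-N-methyloctanamide
Product: 4 (4S)-4-(2-bromoethyl)-N-methoxy-N-methyloctanamide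
Conditions: CBr4, PPh3, CH2Cl2, 0 °C
Reagents that add atoms: carbon tetrabromide, BrC(Br)(Br)Br
Why: The Appel reaction should convert the unhindered primary alcohol into the bromide under neutral conditions that the Weinreb amide tolerates.

Step 4
Reactants: 5 methyl 2-(furan-2-yl)acetate
Product: 6 methyl 2-(5-bromofuran-2-yl)acetate
Conditions: NBS (1.0 equiv), DMF, 0 °C, dark; used promptly
Reagents that add atoms: N-bromosuccinimide, BrN1C(=O)CCC1=O
Why: Electrophilic aromatic bromination of a 2-substituted furan should go to the free α-position C5, and polar, dark conditions disfavour radical bromination of the CH2 next to the ester.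

Step 5
Reactants: 7 5-bromopent-1-ene; 6 methyl 2-(5-bromofuran-2-yl)acetate
Product: 9 methyl 2-[5-(pent-4-en-1-yl)furan-2-yl]acetate, via pent-4-enylzinc bromide 8 (not isolated)
Conditions: Zn dust (TMSCl/BrCH2CH2Br-activated), LiCl, THF, 50 °C; then 6, Pd(OAc)2 (2 mol%), SPhos (4 mol%), THF, rt
Reagents that add atoms: zinc, [Zn] (held in 8 only; none remains in 9)
Why: Negishi sp2–sp3 coupling of a primary alkylzinc halide with a 2-bromofuran should be fast, and the organozinc is too weakly basic to attack the ester or deprotonate its α-CH2.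

Step 6
Reactants: 9 methyl 2-[5-(pent-4-en-1-yl)furan-2-yl]acetate; 4 (4S)-4-(2-bromoethyl)-N-methoxy-N-methyloctanamide
Product: 11 methyl 2-[5-[(8R)-8-butyl-11-[methoxy(methyl)amino]-11-oxoundecyl]furan-2-yl]acetate, via B-alkyl-9-BBN borane 10 (not isolated)
Conditions: 9-BBN, THF, 0 °C → rt; then 4 (0.8 equiv), Pd(OAc)2 (4 mol%), PCy3 (8 mol%), K3PO4·H2O, THF, rt
Reagents that add atoms: 9-BBN (9-borabicyclo[3.3.1]nonane), B1C2CCCC1CCC2 (held in 10 only; none remains in 11)
Why: Anti-Markovnikov hydroboration of the terminal alkene followed by alkyl–alkyl Suzuki–Miyaura coupling with an unhindered primary bromide under a bulky, electron-rich trialkylphosphine/Pd catalyst should form the C5–C6 bond at room temperature; ester, Weinreb amide and furan are compatible, the stereocentre is two carbons from the reacting centre, and the descriptor changes from S to R only through CIP priorities.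

Step 7
Reactants: 11 methyl 2-[5-[(8R)-8-butyl-11-[methoxy(methyl)amino]-11-oxoundecyl]furan-2-yl]acetate
Product: 12 methyl 2-[5-[(8R)-8-butyl-11-oxoundecyl]furan-2-yl]acetate
Conditions: Cp2Zr(H)Cl (1.5–2 equiv), THF, rt, 20–30 min; then H2O/silica gel work-up
Reagents that add atoms: none
Why: Hydrozirconation of the amide carbonyl with the Schwartz reagent (chemoselective amide-to-aldehyde reduction) should deliver one hydride to the more Lewis-basic amide C=O, and since the O-zirconated tetrahedral species releases the aldehyde only on work-up, the methyl ester, the furan and the nascent aldehyde should be left alone.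

**Compound list**

1 | 4-butylcyclohexanone | CCCCC1CCC(=O)CC1 | starting material
2 | (5S)-5-butyloxepan-2-one | CCCC[C@@H]1CCOC(=O)CC1 | intermediate
3 | (4S)-4-(2-hydroxyethyl)-N-methoxy-N-methyloctanamide | CCCC[C@@H](CCC(=O)N(C)OC)CCO | intermediate
4 | (4S)-4-(2-bromoethyl)-N-methoxy-N-methyloctanamide | CCCC[C@@H](CCC(=O)N(C)OC)CCBr | intermediate
5 | methyl 2-(furan-2-yl)acetate | COC(=O)Cc1ccco1 | starting material
6 | methyl 2-(5-bromofuran-2-yl)acetate | COC(=O)Cc1ccc(Br)o1 | intermediate
7 | 5-bromopent-1-ene | C=CCCCBr | starting material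
8 | pent-4-enylzinc bromide | C=CCCC[Zn]Br | intermediate (not isolated)
9 | methyl 2-[5-(pent-4-en-1-yl)furan-2-yl]acetate | COC(=O)Cc1ccc(CCCC=C)o1 | intermediate
10 | methyl 2-[5-[5-(9-borabicyclo[3.3.1]nonan-9-yl)pentyl]furan-2-yl]acetate | COC(=O)Cc1ccc(CCCCCB2C3CCCC2CCC3)o1 | intermediate (not isolated)
11 | methyl 2-[5-[(8R)-8-butyl-11-[methoxy(methyl)amino]-11-oxoundecyl]furan-2-yl]acetate | CCCC[C@@H](CCC(=O)N(C)OC)CCCCCCCc1ccc(CC(=O)OC)o1 | intermediate
12 | methyl 2-[5-[(8R)-8-butyl-11-oxoundecyl]furan-2-yl]acetate | CCCC[C@@H](CCC=O)CCCCCCCc1ccc(CC(=O)OC)o1 | target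

**Step count**

Total steps: 7. Longest linear sequence: 5 steps (steps 1, 2, 3, 6, 7); the furan branch (steps 4, 5) joins at step 6.

**Steps most likely to fail**

Step 1. The flexible n-butyl group may not let the catalyst tell the two enantiotopic migrating methylenes apart well enough, and uncatalysed background oxidation by mCPBA may erode the enantiomeric purity further. The fallback sets out from 1 and uses a different desymmetrisation. Enantioselective deprotonation with a chiral lithium amide (lithium bis(1-phenylethyl)amide, antipode chosen for the S product, TMSCl in situ, THF, −78 °C) should give the silyl enol ether (S)-(4-butylcyclohex-1-en-1-yl)oxy(trimethyl)silane F1. Ozonolysis (O3, CH2Cl2/MeOH, −78 °C) with NaBH4 work-up should cleave the enol double bond to the acid on one arm and the primary alcohol on the other, giving (4S)-4-(2-hydroxyethyl)octanoic acid F2. Amide coupling (MeNH(OMe)·HCl, EDC·HCl, HOBt, N-methylmorpholine, CH2Cl2) then comes back to the route at 3.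

Step 6. Transmetalation from boron to the alkylpalladium bromide may be slow, so that β-hydride elimination of the alkylpalladium species, protodeboronation of 10, or base-induced saponification or α-deprotonation of the furylacetate take over. The fallback sets out from 3 and moves the palladium step to the sp2 C–Br bond of 6. Dess–Martin oxidation should give (4S)-N-methoxy-N-methyl-4-(2-oxoethyl)octanamide F3. Wittig olefination at −78 °C with pent-4-enylidene(triphenyl)phosphorane F4 (from the purchased phosphonium bromide and NaHMDS) should give (4S,6Z)-4-butyl-N-methoxy-N-methylundeca-6,10-dienamide F5; the alkene geometry is of no consequence. 9-BBN should hydroborate only the terminal alkene, to (4S,6Z)-11-(9-borabicyclo[3.3.1]nonan-9-yl)-4-butyl-N-methoxy-N-methylundec-6-enamide F6. B-alkyl Suzuki–Miyaura coupling of F6 with bromofuran 6 (Pd(dppf)Cl2, K3PO4, THF/DMF/H2O) should give methyl 2-[5-[(5Z,8S)-8-butyl-11-[methoxy(methyl)amino]-11-oxoundec-5-en-1-yl]furan-2-yl]acetate F7. Diimide reduction of the alkene (2-nitrobenzenesulfonylhydrazide, Et3N), which spares the furan and the N–O bond, comes back to the route at 11.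

Step 7. Hydride delivery may not stay confined to the amide (attack on the methyl ester, or over-reduction once aldehyde is released), or the enolisable aldehyde may degrade during work-up. The fallback sets out from 4 and fixes the aldehyde oxidation level before any ester is present. DIBAL-H (CH2Cl2, −78 °C) should reduce the Weinreb amide to (4S)-4-(2-bromoethyl)octanal F8. Acetalisation (HC(OMe)3, PPTS, MeOH) should give (4S)-4-(2-bromoethyl)-1,1-dimethoxyoctane F9. The alkyl–alkyl Suzuki–Miyaura coupling of step 6 with borane 10 should give methyl 2-[5-[(8R)-8-butyl-11,11-dimethoxyundecyl]furan-2-yl]acetate F10. Mild hydrolysis (PPTS, acetone/H2O, rt to 40 °C) comes back to the route at 12.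

**Further compounds**

F1 | step 1 | (S)-(4-butylcyclohex-1-en-1-yl)oxy(trimethyl)silane | CCCC[C@H]1CCC(O[Si](C)(C)C)=CC1
F2 | step 1 | (4S)-4-(2-hydroxyethyl)octanoic acid | CCCC[C@@H](CCC(=O)O)CCO
F3 | step 6 | (4S)-N-methoxy-N-methyl-4-(2-oxoethyl)octanamide | CCCC[C@@H](CCC(=O)N(C)OC)CC=O
F4 | step 6 | pent-4-enylidene(triphenyl)phosphorane | C=CCCC=P(c1ccccc1)(c1ccccc1)c1ccccc1
F5 | step 6 | (4S,6Z)-4-butyl-N-methoxy-N-methylundeca-6,10-dienamide | CCCC[C@@H](CCC(=O)N(C)OC)C/C=C\CCC=C
F6 | step 6 | (4S,6Z)-11-(9-borabicyclo[3.3.1]nonan-9-yl)-4-butyl-N-methoxy-N-methylundec-6-enamide | CCCC[C@@H](CCC(=O)N(C)OC)C/C=C\CCCCB1C2CCCC1CCC2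
F7 | step 6 | methyl 2-[5-[(5Z,8S)-8-butyl-11-[methoxy(methyl)amino]-11-oxoundec-5-en-1-yl]furan-2-yl]acetate | CCCC[C@@H](CCC(=O)N(C)OC)C/C=C\CCCCc1ccc(CC(=O)OC)o1
F8 | step 7 | (4S)-4-(2-bromoethyl)octanal | CCCC[C@@H](CCC=O)CCBr
F9 | step 7 | (4S)-4-(2-bromoethyl)-1,1-dimethoxyoctane | CCCC[C@@H](CCC(OC)OC)CCBr
F10 | step 7 | methyl 2-[5-[(8R)-8-butyl-11,11-dimethoxyundecyl]furan-2-yl]acetate | CCCC[C@@H](CCC(OC)OC)CCCCCCCc1ccc(CC(=O)OC)o1
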